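**Strategy**

The route rests on reading the C5–H of the benzene ring, flanked by C4–Br and C6–Br, as the scar of an amino group that has been removed. 1H-Indol-5-amine already carries that nitrogen; its two ortho carbons are C4 and C6, its para carbon is the ring-fusion atom C7a, and the pyrrole ring offers the nucleophilic C3/C2 pair. One exhaustive bromination with N-bromosuccinimide should therefore install all four C–Br bonds (C2, C3, C4, C6) on the unprotected aminoindole, and a reductive deamination then erases the director. N1 stays free because an acyl or sulfonyl group there would shut down C2 bromination.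

Key step: step 1

Remark on the chemistry: 1 is assumed to be used as the free base from a fresh lot (or after a short silica plug under argon), since the free NH2 is what activates C4 and C6 and the compound darkens in air; the order of the single brominations shown in step 1 is the presumed one and every order converges on 6.

**Route**

Step 1
Reactants: 1 1H-indol-5-amine; 2 N-bromosuccinimide
Product: 6 2,3,4,6-tetrabromo-1H-indol-5-amine, via 3-bromo-1H-indol-5-amine 3 (not isolated), via 3,4-dibromo-1H-indol-5-amine 4 (not isolated), via 3,4,6-tribromo-1H-indol-5-amine 5 (not isolated)
Conditions: NBS (4.05 equiv, four portions), anhydrous DMF, −40 → 0 °C, Ar, dark; then aq Na2S2O3/NaHCO3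
Reagents that add atoms: N-bromosuccinimide, O=C1CCC(=O)N1Br
Why: Four consecutive electrophilic aromatic substitutions by positive bromine from NBS are expected: the enamine-like C3 of the pyrrole ring should react first, the free C5–NH2 then activates its ortho carbons C4 and C6 strongly enough to override the bromines already in place, and C2 is taken last, by direct attack or by attack at C3 of the 3-bromoindole and 1,2-shift of bromine. The closest known reaction types are the exhaustive ortho bromination of anilines whose para position is blocked and the 3-then-2 dibromination of NH-indoles with NBS. No ring is closed and no stereocentre is formed. The step needs site selectivity for C4 and C6 over C7 and for carbon over the two nitrogens: C7 is meta to the amine and gets no activation, the para carbon C7a is a quaternary ring-fusion atom, and any N-bromo species formed at N1 or at the amine is itself a bromine donor that passes the halogen on to carbon. Portionwise addition of just four equivalents in the cold and exclusion of water are meant to hold back oxidation of the electron-rich aminoindole to quinoid imines and diversion of the 3-bromoindole stage to an oxindole.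

Step 2
Reactants: 6 2,3,4,6-tetrabromo-1H-indol-5-amine; 7 tert-butyl nitrite
Product: 9 2,3,4,6-tetrabromo-1H-indole, via 2,3,4,6-tetrabromo-1H-indole-5-diazonium hydroxide 8 (not isolated)
Conditions: t-BuONO (1.5 equiv), THF, 0 °C then 60 °C, Ar
Reagents that add atoms: none
Why: Aprotic diazotization of the di-ortho-brominated amine by the alkyl nitrite followed by radical-chain hydrodediazoniation, in which the C5 aryl radical takes a hydrogen atom from C2 of the solvent tetrahydrofuran, is the established way to deaminate 2,6-dihaloanilines; C2 and C3 are blocked against C-nitrosation, a diazonium at C5 has no neighbouring nucleophile to cyclize onto, and the four C–Br bonds should be untouched.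

**Compound list**

1 | 1H-indol-5-amine | Nc1ccc2[nH]ccc2c1 | starting material
2 | N-bromosuccinimide | O=C1CCC(=O)N1Br | starting material
3 | 3-bromo-1H-indol-5-amine | Nc1ccc2[nH]cc(Br)c2c1 | intermediate
4 | 3,4-dibromo-1H-indol-5-amine | Nc1ccc2[nH]cc(Br)c2c1Br | intermediate
5 | 3,4,6-tribromo-1H-indol-5-amine | Nc1c(Br)cc2[nH]cc(Br)c2c1Br | intermediate
6 | 2,3,4,6-tetrabromo-1H-indol-5-amine | Nc1c(Br)cc2[nH]c(Br)c(Br)c2c1Br | intermediate
7 | tert-butyl nitrite | CC(C)(C)ON=O | starting material
8 | 2,3,4,6-tetrabromo-1H-indole-5-diazonium hydroxide (ion pair, in equilibrium with its covalent diazohydroxide) | [OH-].N#[N+]c1c(Br)cc2[nH]c(Br)c(Br)c2c1Br | intermediate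
9 | 2,3,4,6-tetrabromo-1H-indole | Brc1cc(Br)c2c(Br)c(Br)[nH]c2c1 | target

**Step count and risks**

Total step count: 2. Longest linear sequence: 2 steps, from 1 to 9.

The route has only two steps, so both are ranked, the riskier first.

1. Step 1. What may go wrong: oxidative breakdown of the electron-rich amine by NBS before the ring is fully brominated, or slow entry of the last bromine (at C2, or into the crowded C3/C4 peri region), which would leave mixtures of under-brominated amines. The fallback sets out from 1 and masks the amine while the pyrrole ring is brominated. Trifluoroacetic anhydride and pyridine in CH2Cl2 at −20 °C should give N-(1H-indol-5-yl)-2,2,2-trifluoroacetamide F1. Two equivalents of NBS in THF at −78 → 0 °C should then brominate only C3 and C2 to give N-(2,3-dibromo-1H-indol-5-yl)-2,2,2-trifluoroacetamide F2. K2CO3 in aqueous methanol should cleave the amide to 2,3-dibromo-1H-indol-5-amine F3. This amine, less easily oxidized because of its two bromines, is then dibrominated at its ortho carbons C4 and C6 with two equivalents of NBS in DMF at −20 °C, which comes back to the route at 6.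

2. Step 2. What may go wrong: diazotization that stalls at the hindered, electron-poor nitrogen, nitrosation at N1, or loss of the N1 proton from the diazonium ion to give a neutral quinoid diazo species that does not enter the radical chain. The fallback sets out from 6 and caps N1 before the deamination. Boc2O with catalytic DMAP in MeCN at room temperature should acylate only the indole nitrogen, the di-ortho-brominated amine being too hindered, and give tert-butyl 5-amino-2,3,4,6-tetrabromo-1H-indole-1-carboxylate F4. t-BuONO in THF at 60 °C should then give tert-butyl 2,3,4,6-tetrabromo-1H-indole-1-carboxylate F5. K2CO3 in methanol at room temperature should remove the carbamate from the acidic, electron-poor indole nitrogen, which comes back to the route at 9.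

Further compounds
F1 | step 1 | N-(1H-indol-5-yl)-2,2,2-trifluoroacetamide | O=C(Nc1ccc2[nH]ccc2c1)C(F)(F)F
F2 | step 1 | N-(2,3-dibromo-1H-indol-5-yl)-2,2,2-trifluoroacetamide | O=C(Nc1ccc2[nH]c(Br)c(Br)c2c1)C(F)(F)F
F3 | step 1 | 2,3-dibromo-1H-indol-5-amine | Nc1ccc2[nH]c(Br)c(Br)c2c1
F4 | step 2 | tert-butyl 5-amino-2,3,4,6-tetrabromo-1H-indole-1-carboxylate | CC(C)(C)OC(=O)n1c(Br)c(Br)c2c(Br)c(N)c(Br)cc12
F5 | step 2 | tert-butyl 2,3,4,6-tetrabromo-1H-indole-1-carboxylate | CC(C)(C)OC(=O)n1c(Br)c(Br)c2c(Br)cc(Br)cc12
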